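## The problem

Numbering follows the hydrindane: C1 (2‑methylbutanoyloxy), C2 (ketone), C3 (1‑acetoxyethyl, carbinol carbon C1′), C3a, C4 (isopropyl), C5, C6 (pentenoyloxy), C7 (methylene), C7a.

The target 24 is a trans‑fused hydrindan‑2‑one. Ring A is a cyclohexane with an exocyclic methylene at C7, an axial acyloxy group at C6 and an equatorial isopropyl group at C4. Ring B is a cyclopentanone whose carbonyl is flanked by two stereogenic α‑carbons, C1 and C3. Eight stereocentres and one E alkene must be set. C3a is the hub: once it is fixed relative to C4, the groups at C7a and C3 can be delivered anti to its branch on a cyclopentenone. C1 is the awkward one, because its oxygen must sit cis to the C7a–C7 bond, against the steric bias. Three different esters sit on three secondary alcohols, so each oxygen needs its own acyl group. Ring B is fragile: the β‑acetoxy ketone eliminates under base and both C1 and C3 are enolisable, so strong base is excluded once these groups are present. The enabling feature is in ring A: the methylene carbon C7 is bonded directly to the carbinol carbon C6, which is what a 1‑substituted vinyl metal and an aldehyde give in one bond‑forming event.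

## Retrosynthesis

**C6–O acyl bond (24 ⇒ 22 + 23).** The pentenoate is removed first because its alcohol is the one the ring closure creates. The ring closure can then run on a substrate that already carries the other two acyl groups, and no protecting group is needed after the bicycle exists. Removing the C1 or C1′ ester first would leave a free hydroxy ketone to acylate beside an allylic ester. The forward esterification of 22 with acid 23 must retain C6, keep the E geometry and not eliminate the acetate.

**C6–C7 bond (22 ⇒ 21).** Ring A is opened between the methylene‑bearing carbon and the carbinol carbon. The neighbouring options are weaker: methylenation of a C7 ketone leaves C6 to a late allylic oxidation of uncertain regio‑ and stereochemistry, and cuts at C7–C7a or C3a–C4 break bonds between stereocentres. This cut removes one ring and one stereocentre and leaves cyclopentanone 21. The forward reaction must form a vinyl metal from the iodide, add to the aldehyde only, close a six‑membered ring and place the oxygen axial.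

**C1–O bond with inversion (21 ⇒ 20 ⇒ 18 + 19).** Aldehyde 21 comes from dimethyl acetal 20. The 2‑methylbutanoate is cut at the C1–O bond, not the acyl bond. Any electrophilic oxygenation of a C1–C2 enol derivative enters anti to the C7a substituent and gives the trans ketol 18. Displacing the activated hydroxyl of 18 with the carboxylate of 19 installs the ester and corrects C1 in one step. The forward reaction is an SN2 at an α‑keto carbinol on the more hindered face.

**C7a–C7 bond and C1 oxygen (18 ⇒ 17 ⇒ 15 ⇒ 14).** The iodoalkene is traced to vinylsilane 17 and this to silyl enol ether 15, the product of conjugate addition of a 1‑silylvinyl copper reagent to enone 14. The alternative, an iodoalkene from a methyl ketone, would require telling an acetyl group from the ring ketone. The conjugate addition brings in C7 and the methylene carbon together and fixes the enol ether on the C1 side, so oxygen can only go to C1. The forward steps need anti addition relative to the C3a branch, selective epoxidation of the enol ether, and ipso iododesilylation.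

**C3–C1′ bond (14 ⇒ 13 ⇒ 9 + 10).** The side chain comes from an aldol between the α′‑enolate of cyclopentenone 9 and acetaldehyde 10, then acetylation. This is done here, not on the bicycle, because 9 has one α′‑position, carries no acyloxy ketone, and tolerates strong base. The aldol must go anti to the C3a branch and syn at C1′.

**Ring B (9 ⇒ 8 ⇒ 7 ⇒ 6).** The cyclopentenone is opened at its C=C bond: ring‑closing metathesis of dienone 8, made from ester 6 through amide 7. An aldol‑condensation route would pass through an aldehyde that is epimerisable at C3a. The precursor is acyclic with two stereocentres.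

**C3–C3a bond (6 ⇒ 5).** C3a must be set relative to C4 in an open chain, where induction by an all‑carbon stereocentre is unreliable. A Johnson–Claisen rearrangement of allylic alcohol 5 transfers chirality from a reagent‑set carbinol to C3a. It also supplies C3 and C2 as the acetate unit and a propenyl group as the metathesis partner. The forward step needs a chair transition state and a pure E alkene.

**Chain from the terpene (5 ⇒ 4 ⇒ 3 ⇒ 1).** Alcohol 5 comes from enone 4 by oxazaborolidine reduction, 4 from its Z isomer 3, and 3 from ozonolysis of (R)‑α‑phellandrene 1. The terpene supplies C4 with its isopropyl group, C5, C6 at the aldehyde level, and C3a and C7a as the enone carbons. Its methyl‑bearing carbon and methyl group serve only as the relay carbinol and are later lost as propene.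

## Roads not taken

**Alternative 1:** The cut is through C3a–C7a and C4–C5. Trienal A1, activated as an iminium ion by a chiral secondary amine, would undergo intramolecular Diels–Alder reaction to hydrindene carbaldehyde A2, closing both rings at once.
- Merits: one step builds the bicycle and sets C3a, C7a and C4 under catalyst control. In ring‑forming economy it is better than the chosen plan.
- Weak points: A2 has a formyl group where the isopropyl must be, and no oxygen at C1. Its ring A holds a methyl‑substituted C6=C7 alkene, which would still need an allylic oxidation with transposition to give the methylene and C6 carbinol. Oxygenation at C1 would have to be directed to one of two CH2 groups beside a masked ketone.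
- Comparison: the chosen plan is longer, but it delivers the methylene/carbinol pair with fixed regiochemistry and places C1 oxygen by a regiospecific enol ether.

**Alternative 2:** The cut is C1–C7a. Keto aldehyde A3 would cyclise by an enolexo aldol to hydroxy hydrindanone A4.
- Merits: ring A is pre‑formed with the isopropyl group, the C7 ketone is a handle for methylenation, and the aldol brings in the C1 oxygen. It reaches the hydrindane in fewer steps than the chosen plan.
- Weak points: the ketone must enolise toward C7a and not C6. C1 and the ring fusion are set under reversible conditions. The C1 and C2 oxygens arrive at the wrong oxidation levels and must be exchanged. The C6 oxygen still depends on a late allylic oxidation that must deliver the axial alcohol.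
- Comparison: the chosen plan gives up the shorter entry in return for a C6 stereocentre formed in the ring‑closing step itself.

**Alternative 3:** The cut is C3–C3a. Diazo diketone A5 with Rh2(OAc)4 would insert into the equatorial C–H at C3a to give acetyl hydrindanone A6.
- Merits: it forms a C–C bond at an unactivated CH2 with retention, so trans fusion follows from the substrate. It is the most direct way to a fully substituted ring B.
- Weak points: A6 is a 2‑acyl cyclopentanone, so C3 is labile. The acetyl group must be reduced to the (S) carbinol beside the ring ketone. Ring A still needs methylenation and C6 oxidation.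
- Comparison: the chosen plan sets C1′ by an aldol on a simple enone and avoids a 1,3‑dicarbonyl. Its cost is opening and re‑closing ring A.

Key step: step 15

Assumption: (2R)‑2‑methylbutanoic acid 19, (2E)‑3‑methylpent‑2‑enoic acid 23 and (1‑bromoethenyl)trimethylsilane are taken as purchased, stereochemically pure reagents.

## Route

Step 1
Reactants: 1 (5R)-2-methyl-5-(propan-2-yl)cyclohexa-1,3-diene [(R)-α-phellandrene]
Product: 3 (3Z,5R)-7,7-dimethoxy-5-(propan-2-yl)hept-3-en-2-one, via keto aldehyde 2 (not isolated)
Conditions: O3 (1.0 equiv), CH2Cl2/MeOH, −78 °C; Me2S, −78 °C → rt; then HC(OMe)3, TsOH·H2O (cat.), MeOH, 0 °C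
Reagents that add atoms: ozone, [O-][O+]=O; trimethyl orthoformate, COC(OC)OC
Why: Ozonolysis with reductive work-up: the electrophile should consume the methyl-substituted, more electron-rich alkene of the diene first and leave a deactivated cis-enone; orthoformate exchange acetalises the aldehyde only, and C5 of 3 is the untouched stereocentre of 1.

Step 2
Reactants: 3 (3Z,5R)-7,7-dimethoxy-5-(propan-2-yl)hept-3-en-2-one
Product: 4 (3E,5R)-7,7-dimethoxy-5-(propan-2-yl)hept-3-en-2-one
Conditions: I2 (2 mol %), CH2Cl2, rt, daylight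
Reagents that add atoms: none
Why: Iodine-catalysed Z to E isomerisation by reversible iodine-atom addition should give the thermodynamic trans-enone without touching the γ-stereocentre; geometric purity matters because step 4 reads the alkene geometry into C3a.

Step 3
Reactants: 4 (3E,5R)-7,7-dimethoxy-5-(propan-2-yl)hept-3-en-2-one
Product: 5 (2S,3E,5R)-7,7-dimethoxy-5-(propan-2-yl)hept-3-en-2-ol
Conditions: (R)-tetrahydro-1-methyl-3,3-diphenyl-1H,3H-pyrrolo[1,2-c][1,3,2]oxazaborole [(R)-Me-CBS] (0.2 equiv), catecholborane, toluene, −78 °C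
Reagents that add atoms: none
Why: Corey–Bakshi–Shibata reduction: the alkenyl group acts as the large substituent, so the (R)-catalyst should deliver hydride to give the (2S) allylic alcohol under reagent control, with 1,2-reduction favoured by catecholborane at low temperature.

Step 4
Reactants: 5 (2S,3E,5R)-7,7-dimethoxy-5-(propan-2-yl)hept-3-en-2-ol
Product: 6 methyl (3S,4R)-6,6-dimethoxy-4-(propan-2-yl)-3-[(1E)-prop-1-en-1-yl]hexanoate
Conditions: MeC(OMe)3, EtCO2H (cat.), xylenes, 135 °C, MeOH distilled off
Reagents that add atoms: trimethyl orthoacetate, CC(OC)(OC)OC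
Why: Johnson–Claisen rearrangement: the ketene acetal formed in situ rearranges through a chair with the carbinol methyl equatorial, so the (2S,3E) alcohol should transfer its chirality to the new (3S) centre (future C3a) and leave an (E)-propenyl group; the methyl orthoester keeps the dimethyl acetal intact.

Step 5
Reactants: 6 methyl (3S,4R)-6,6-dimethoxy-4-(propan-2-yl)-3-[(1E)-prop-1-en-1-yl]hexanoate
Product: 7 (3S,4R)-N,6,6-trimethoxy-N-methyl-4-(propan-2-yl)-3-[(1E)-prop-1-en-1-yl]hexanamide
Conditions: MeNHOMe·HCl, i-PrMgCl, THF, −20 → 0 °C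
Reagents that add atoms: N,O-dimethylhydroxylamine hydrochloride, CNOC.Cl
Why: Weinreb amide formation from the ester with the magnesium amide; the only acidic position is a CH2, so no stereocentre is at risk.

Step 6
Reactants: 7 (3S,4R)-N,6,6-trimethoxy-N-methyl-4-(propan-2-yl)-3-[(1E)-prop-1-en-1-yl]hexanamide
Product: 8 (5S,6R)-8,8-dimethoxy-6-(propan-2-yl)-5-[(1E)-prop-1-en-1-yl]oct-1-en-3-one
Conditions: CH2=CHMgBr, THF, −78 → 0 °C; cold aq. NH4Cl
Reagents that add atoms: vinylmagnesium bromide, C=C[Mg]Br
Why: Weinreb ketone synthesis: the chelated tetrahedral adduct stops at single addition, and a cold, mildly acidic quench releases the vinyl ketone before the liberated amine can add to it.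

Step 7
Reactants: 8 (5S,6R)-8,8-dimethoxy-6-(propan-2-yl)-5-[(1E)-prop-1-en-1-yl]oct-1-en-3-one
Product: 9 (4S)-4-[(3R)-1,1-dimethoxy-4-methylpentan-3-yl]cyclopent-2-en-1-one
Conditions: second-generation Grubbs catalyst (5 mol %), CH2Cl2 (0.01 M), 40 °C
Reagents that add atoms: none
Why: Ring-closing metathesis of a 1,6-dien-3-one: the ruthenium carbene loads on the propenyl group, closes onto the vinyl ketone and expels propene, leaving both stereocentres untouched.

Step 8
Reactants: 9 (4S)-4-[(3R)-1,1-dimethoxy-4-methylpentan-3-yl]cyclopent-2-en-1-one; 10 acetaldehyde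
Product: 13 (4S,5R)-4-[(3R)-1,1-dimethoxy-4-methylpentan-3-yl]-5-[(1S)-1-hydroxyethyl]cyclopent-2-en-1-one, via lithium enolate 11 (not isolated), via titanium enolate 12 (not isolated)
Conditions: LiN(iPr)2, THF, −78 °C; ClTi(OiPr)3, −78 → −40 °C; MeCHO, −78 °C
Reagents that add atoms: none
Why: Aldol addition of the kinetic α′-enolate: acetaldehyde should add anti to the C4 branch, and triisopropoxytitanium enolates of cyclic ketones favour the syn aldol, which is the required (5R,1′S) pair.

Step 9
Reactants: 13 (4S,5R)-4-[(3R)-1,1-dimethoxy-4-methylpentan-3-yl]-5-[(1S)-1-hydroxyethyl]cyclopent-2-en-1-one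
Product: 14 (1S)-1-[(1R,5S)-5-[(3R)-1,1-dimethoxy-4-methylpentan-3-yl]-2-oxocyclopent-3-en-1-yl]ethyl acetate
Conditions: Ac2O, pyridine, DMAP (cat.), CH2Cl2, 0 °C
Reagents that add atoms: acetic anhydride, CC(=O)OC(C)=O
Why: Acetylation under nucleophilic catalysis, kept cold and short so that the new β-acetoxy ketone neither eliminates nor undergoes retro-aldol cleavage.

Step 10
Reactants: 14 (1S)-1-[(1R,5S)-5-[(3R)-1,1-dimethoxy-4-methylpentan-3-yl]-2-oxocyclopent-3-en-1-yl]ethyl acetate
Product: 15 (1S)-1-[(1R,4R,5S)-5-[(3R)-1,1-dimethoxy-4-methylpentan-3-yl]-4-[1-(trimethylsilyl)ethenyl]-2-[(trimethylsilyl)oxy]cyclopent-2-en-1-yl]ethyl acetate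
Conditions: CH2=C(SiMe3)MgBr (from the bromide and Mg), CuBr·SMe2 (20 mol %), Me3SiCl, THF, −78 °C; Et3N, pentane, cold work-up
Reagents that add atoms: [1-(trimethylsilyl)ethenyl]magnesium bromide, C=C([Mg]Br)[Si](C)(C)C; chlorotrimethylsilane, C[Si](C)(C)Cl
Why: Copper-catalysed conjugate addition accelerated and trapped by Me3SiCl: the vinyl group should enter anti to the adjacent branch (trans across C3a–C7a), and the enolate is fixed as the silyl enol ether on the C1 side, away from the acetoxy-bearing carbon.

Step 11
Reactants: 15 (1S)-1-[(1R,4R,5S)-5-[(3R)-1,1-dimethoxy-4-methylpentan-3-yl]-4-[1-(trimethylsilyl)ethenyl]-2-[(trimethylsilyl)oxy]cyclopent-2-en-1-yl]ethyl acetate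
Product: 17 (1S)-1-[(1R,2S,3R,4S)-2-[(3R)-1,1-dimethoxy-4-methylpentan-3-yl]-4-hydroxy-5-oxo-3-[1-(trimethylsilyl)ethenyl]cyclopentyl]ethyl acetate, via silyloxy ketone 16 (not isolated)
Conditions: mCPBA (1.05 equiv), CH2Cl2, −20 °C; then citric acid, MeOH, 0 °C
Reagents that add atoms: 3-chloroperbenzoic acid, O=C(OO)c1cccc(Cl)c1
Why: Rubottom oxidation: the silyl enol ether is epoxidised much faster than the vinylsilane, from the face opposite its two allylic substituents, so after silyl migration and mild acid the hydroxyl should stand trans to the silylvinyl group.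

Step 12
Reactants: 17 (1S)-1-[(1R,2S,3R,4S)-2-[(3R)-1,1-dimethoxy-4-methylpentan-3-yl]-4-hydroxy-5-oxo-3-[1-(trimethylsilyl)ethenyl]cyclopentyl]ethyl acetate
Product: 18 (1S)-1-[(1R,2S,3R,4S)-2-[(3R)-1,1-dimethoxy-4-methylpentan-3-yl]-4-hydroxy-3-(1-iodoethenyl)-5-oxocyclopentyl]ethyl acetate
Conditions: NIS, 2,6-lutidine, (CF3)2CHOH, 0 °C
Reagents that add atoms: N-iodosuccinimide, O=C1CCC(=O)N1I
Why: Iododesilylation: iodonium transfer to the vinylsilane in the ionising solvent followed by loss of silicon should give the 2-iodoalk-1-ene; the cold, buffered medium should spare the acetal, the acetate and the ketol.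

Step 13
Reactants: 18 (1S)-1-[(1R,2S,3R,4S)-2-[(3R)-1,1-dimethoxy-4-methylpentan-3-yl]-4-hydroxy-3-(1-iodoethenyl)-5-oxocyclopentyl]ethyl acetate; 19 (2R)-2-methylbutanoic acid
Product: 20 (1R,2R,3S,4R)-4-[(1S)-1-(acetyloxy)ethyl]-3-[(3R)-1,1-dimethoxy-4-methylpentan-3-yl]-2-(1-iodoethenyl)-5-oxocyclopentyl (2R)-2-methylbutanoate
Conditions: PPh3, DIAD, toluene, 0 °C → rt
Reagents that add atoms: none
Why: Mitsunobu esterification: the α-keto carbinol is activated as its oxyphosphonium salt and displaced by the carboxylate with inversion (SN2, helped by the adjacent carbonyl), turning the trans hydroxyl into the cis (1R) ester; anti elimination is blocked because the only β-hydrogen is cis to the leaving group.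

Step 14
Reactants: 20 (1R,2R,3S,4R)-4-[(1S)-1-(acetyloxy)ethyl]-3-[(3R)-1,1-dimethoxy-4-methylpentan-3-yl]-2-(1-iodoethenyl)-5-oxocyclopentyl (2R)-2-methylbutanoate
Product: 21 (1R,2R,3S,4R)-4-[(1S)-1-(acetyloxy)ethyl]-2-(1-iodoethenyl)-3-[(3R)-2-methyl-5-oxopentan-3-yl]-5-oxocyclopentyl (2R)-2-methylbutanoate
Conditions: TFA, H2O, CH2Cl2, 0 °C
Reagents that add atoms: water, O
Why: Acid-catalysed hydrolysis of the dimethyl acetal; the esters, the iodoalkene and both α-stereocentres of the ketone should tolerate cold aqueous acid.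

Step 15
Reactants: 21 (1R,2R,3S,4R)-4-[(1S)-1-(acetyloxy)ethyl]-2-(1-iodoethenyl)-3-[(3R)-2-methyl-5-oxopentan-3-yl]-5-oxocyclopentyl (2R)-2-methylbutanoate
Product: 22 (1R,3R,3aR,4R,6S,7aS)-3-[(1S)-1-(acetyloxy)ethyl]-6-hydroxy-7-methylidene-2-oxo-4-(propan-2-yl)octahydro-1H-inden-1-yl (2R)-2-methylbutanoate
Conditions: CrCl2 (8 equiv), NiCl2 (1 mol % of CrCl2), degassed DMSO/THF, rt, 0.005 M
Reagents that add atoms: none
Why: Nozaki–Hiyama–Kishi reaction: NiCl2 is reduced by CrCl2 to zerovalent nickel, which inserts into the vinyl C–I bond, and transmetalation to trivalent chromium gives a vinylchromium species that adds to the aldehyde, two equivalents of divalent chromium being consumed per bond. The closest known reaction type is the intramolecular nickel/chromium coupling of 2-iodoalk-1-enes with aldehydes to give 2-methylenecycloalkanols. Ring A closes in a 6-exo-trig mode, the vinyl carbon attacking the carbonyl carbon with the oxygen outside the ring. The one new stereocentre, C6, is controlled by a chair-like transition state in which the two ring B bonds (already trans) and the isopropyl group are equatorial and the chromium-bound oxygen takes the axial site to avoid allylic 1,3-strain with the developing methylene, giving the (6S) alcohol. The step needs chemoselectivity for the aldehyde over the ketone and two esters, which the low basicity and aldehyde preference of organochromium reagents provide, and CrCl2 is too weak a reductant to cleave the α-acyloxy ketone. High dilution suppresses intermolecular coupling.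

Step 16
Reactants: 22 (1R,3R,3aR,4R,6S,7aS)-3-[(1S)-1-(acetyloxy)ethyl]-6-hydroxy-7-methylidene-2-oxo-4-(propan-2-yl)octahydro-1H-inden-1-yl (2R)-2-methylbutanoate; 23 (2E)-3-methylpent-2-enoic acid
Product: 24 (1R,3R,3aR,4R,6S,7aS)-3-[(1S)-1-(acetyloxy)ethyl]-7-methylidene-1-{[(2R)-2-methylbutanoyl]oxy}-2-oxo-4-(propan-2-yl)octahydro-1H-inden-6-yl (2E)-3-methylpent-2-enoate
Conditions: DIC, DMAP (0.2 equiv), CH2Cl2, 0 °C → rt
Reagents that add atoms: none
Why: Steglich esterification of the axial allylic alcohol with retention at C6; catalytic DMAP at low temperature should limit isomerisation of the enoyl donor and elimination of the β-acetoxy ketone.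

## Compound list

1 | (5R)-2-methyl-5-(propan-2-yl)cyclohexa-1,3-diene [(R)-α-phellandrene] | CC1=CC[C@H](C(C)C)C=C1 | starting material
2 | (3R,4Z)-6-oxo-3-(propan-2-yl)hept-4-enal | CC(=O)/C=C\[C@@H](C(C)C)CC=O | intermediate
3 | (3Z,5R)-7,7-dimethoxy-5-(propan-2-yl)hept-3-en-2-one | CC(=O)/C=C\[C@@H](C(C)C)CC(OC)OC | intermediate
4 | (3E,5R)-7,7-dimethoxy-5-(propan-2-yl)hept-3-en-2-one | CC(=O)/C=C/[C@@H](C(C)C)CC(OC)OC | intermediate
5 | (2S,3E,5R)-7,7-dimethoxy-5-(propan-2-yl)hept-3-en-2-ol | C[C@H](O)/C=C/[C@@H](C(C)C)CC(OC)OC | intermediate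
6 | methyl (3S,4R)-6,6-dimethoxy-4-(propan-2-yl)-3-[(1E)-prop-1-en-1-yl]hexanoate | COC(=O)C[C@@H](/C=C/C)[C@@H](C(C)C)CC(OC)OC | intermediate
7 | (3S,4R)-N,6,6-trimethoxy-N-methyl-4-(propan-2-yl)-3-[(1E)-prop-1-en-1-yl]hexanamide | CON(C)C(=O)C[C@@H](/C=C/C)[C@@H](C(C)C)CC(OC)OC | intermediate
8 | (5S,6R)-8,8-dimethoxy-6-(propan-2-yl)-5-[(1E)-prop-1-en-1-yl]oct-1-en-3-one | C=CC(=O)C[C@@H](/C=C/C)[C@@H](C(C)C)CC(OC)OC | intermediate
9 | (4S)-4-[(3R)-1,1-dimethoxy-4-methylpentan-3-yl]cyclopent-2-en-1-one | O=C1C=C[C@H](C1)[C@@H](C(C)C)CC(OC)OC | intermediate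
10 | acetaldehyde | CC=O | starting material
11 | lithium α′-enolate of 9 (cross-conjugated dienolate) | [Li]OC1=C[C@H]([C@@H](C(C)C)CC(OC)OC)C=C1 | intermediate
12 | triisopropoxytitanium α′-enolate of 9 | CC(C)O[Ti](OC(C)C)(OC(C)C)OC1=C[C@H]([C@@H](C(C)C)CC(OC)OC)C=C1 | intermediate
13 | (4S,5R)-4-[(3R)-1,1-dimethoxy-4-methylpentan-3-yl]-5-[(1S)-1-hydroxyethyl]cyclopent-2-en-1-one | O=C1C=C[C@@H]([C@@H](C(C)C)CC(OC)OC)[C@@H]1[C@H](C)O | intermediate
14 | (1S)-1-[(1R,5S)-5-[(3R)-1,1-dimethoxy-4-methylpentan-3-yl]-2-oxocyclopent-3-en-1-yl]ethyl acetate | O=C1C=C[C@@H]([C@@H](C(C)C)CC(OC)OC)[C@@H]1[C@H](C)OC(C)=O | intermediate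
15 | (1S)-1-[(1R,4R,5S)-5-[(3R)-1,1-dimethoxy-4-methylpentan-3-yl]-4-[1-(trimethylsilyl)ethenyl]-2-[(trimethylsilyl)oxy]cyclopent-2-en-1-yl]ethyl acetate | C=C([Si](C)(C)C)[C@H]1C=C(O[Si](C)(C)C)[C@@H]([C@H](C)OC(C)=O)[C@@H]1[C@@H](C(C)C)CC(OC)OC | intermediate
16 | (1S)-1-[(1R,2S,3R,4S)-2-[(3R)-1,1-dimethoxy-4-methylpentan-3-yl]-5-oxo-3-[1-(trimethylsilyl)ethenyl]-4-[(trimethylsilyl)oxy]cyclopentyl]ethyl acetate | C=C([Si](C)(C)C)[C@H]1[C@H](O[Si](C)(C)C)C(=O)[C@@H]([C@H](C)OC(C)=O)[C@@H]1[C@@H](C(C)C)CC(OC)OC | intermediate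
17 | (1S)-1-[(1R,2S,3R,4S)-2-[(3R)-1,1-dimethoxy-4-methylpentan-3-yl]-4-hydroxy-5-oxo-3-[1-(trimethylsilyl)ethenyl]cyclopentyl]ethyl acetate | C=C([Si](C)(C)C)[C@H]1[C@H](O)C(=O)[C@@H]([C@H](C)OC(C)=O)[C@@H]1[C@@H](C(C)C)CC(OC)OC | intermediate
18 | (1S)-1-[(1R,2S,3R,4S)-2-[(3R)-1,1-dimethoxy-4-methylpentan-3-yl]-4-hydroxy-3-(1-iodoethenyl)-5-oxocyclopentyl]ethyl acetate | C=C(I)[C@H]1[C@H](O)C(=O)[C@@H]([C@H](C)OC(C)=O)[C@@H]1[C@@H](C(C)C)CC(OC)OC | intermediate
19 | (2R)-2-methylbutanoic acid | CC[C@@H](C)C(=O)O | starting material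
20 | (1R,2R,3S,4R)-4-[(1S)-1-(acetyloxy)ethyl]-3-[(3R)-1,1-dimethoxy-4-methylpentan-3-yl]-2-(1-iodoethenyl)-5-oxocyclopentyl (2R)-2-methylbutanoate | C=C(I)[C@H]1[C@@H](OC(=O)[C@H](C)CC)C(=O)[C@@H]([C@H](C)OC(C)=O)[C@@H]1[C@@H](C(C)C)CC(OC)OC | intermediate
21 | (1R,2R,3S,4R)-4-[(1S)-1-(acetyloxy)ethyl]-2-(1-iodoethenyl)-3-[(3R)-2-methyl-5-oxopentan-3-yl]-5-oxocyclopentyl (2R)-2-methylbutanoate | C=C(I)[C@H]1[C@@H](OC(=O)[C@H](C)CC)C(=O)[C@@H]([C@H](C)OC(C)=O)[C@@H]1[C@@H](C(C)C)CC=O | intermediate
22 | (1R,3R,3aR,4R,6S,7aS)-3-[(1S)-1-(acetyloxy)ethyl]-6-hydroxy-7-methylidene-2-oxo-4-(propan-2-yl)octahydro-1H-inden-1-yl (2R)-2-methylbutanoate | C=C1[C@H]2[C@@H](OC(=O)[C@H](C)CC)C(=O)[C@@H]([C@H](C)OC(C)=O)[C@@H]2[C@@H](C(C)C)C[C@@H]1O | intermediate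
23 | (2E)-3-methylpent-2-enoic acid | CC/C(C)=C/C(=O)O | starting material
24 | (1R,3R,3aR,4R,6S,7aS)-3-[(1S)-1-(acetyloxy)ethyl]-7-methylidene-1-{[(2R)-2-methylbutanoyl]oxy}-2-oxo-4-(propan-2-yl)octahydro-1H-inden-6-yl (2E)-3-methylpent-2-enoate | C=C1[C@@H]2[C@H]([C@H]([C@H](C)OC(C)=O)C(=O)[C@@H]2OC(=O)[C@H](C)CC)[C@@H](C(C)C)C[C@@H]1OC(=O)/C=C(\C)CC | target

## Step count and risks

Total step count: 16. Longest linear sequence: 16 steps (1 to 24).

**Step 15 (key step).** The likely failure is poor facial selectivity at the aldehyde, so that the equatorial alkoxide forms, together with some protonation of the vinylchromium intermediate before ring closure. The fallback accepts the wrong epimer: from 21 the same conditions would give the C6‑epimeric equatorial alcohol F1. Mitsunobu esterification of F1 with acid 23 (PPh3, DIAD) inverts C6 while installing the enoate and rejoins the route at 24. An SN2′ course on the allylic system is the hazard of this fallback.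

**Step 1.** Ozone may attack the disubstituted alkene of the diene competitively, or the vinyl carbonyl oxide may rearrange, lowering regioselectivity. The fallback separates oxidation from cleavage. From 1, dihydroxylation with OsO4 (cat.) and N‑methylmorpholine N‑oxide should take the trisubstituted alkene, because a cis‑disubstituted ring alkene is the poorest class of substrate for osmylation. This gives the cyclohexenediol F2. Cleavage with NaIO4 gives keto aldehyde 2, and acetalisation as in step 1 returns to 3.

**Step 8.** The risk is insufficient syn selectivity at the carbinol carbon, or retro‑aldol cleavage on warming. The fallback makes the anti aldol deliberately and inverts it. From 9, enolisation with Cy2BCl and Et3N and addition of 10 should give the anti aldol F3, since cyclic ketone boron enolates are anti‑selective. Mitsunobu reaction of F3 with acetic acid inverts C1′ and acetylates in one step, rejoining at 14. Dehydration of the β‑hydroxy ketone is the competing process to watch.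

**Step 12.** With a 1,1‑disubstituted vinylsilane the electrophile may add without loss of silicon, or the ketone may be iodinated at C3. The fallback changes the two‑carbon nucleophile to an alkyne.
- From 14, conjugate addition of (trimethylsilyl)ethynylzinc bromide promoted by TBSOTf gives silyl enol ether F4.
- Rubottom oxidation (mCPBA, then HF·pyridine) gives ketol F5.
- Mitsunobu reaction with 19 gives ester F6.
- Protiodesilylation with catalytic AgNO3 in aqueous acetone gives terminal alkyne F7.
- NaI, Me3SiCl and H2O in MeCN add HI in the Markovnikov sense and cleave the acetal, rejoining at 21.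

**Step 13.** Displacement on the face that carries the iodovinyl group may be slow, allowing enolisation and loss of configuration at C1. The fallback uses a sulfonate leaving group and a preformed carboxylate. From 18, Tf2O and pyridine give triflate F8. Cesium (2R)‑2‑methylbutanoate with 18‑crown‑6 in toluene then displaces it with inversion, rejoining at 20.

## Further compounds

F1 | step 15 | (1R,3R,3aR,4R,6R,7aS)-3-[(1S)-1-(acetyloxy)ethyl]-6-hydroxy-7-methylidene-2-oxo-4-(propan-2-yl)octahydro-1H-inden-1-yl (2R)-2-methylbutanoate | C=C1[C@H]2[C@@H](OC(=O)[C@H](C)CC)C(=O)[C@@H]([C@H](C)OC(C)=O)[C@@H]2[C@@H](C(C)C)C[C@H]1O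
F2 | step 1 | (1S,2R,5R)-2-methyl-5-(propan-2-yl)cyclohex-3-ene-1,2-diol | C[C@]1(O)[C@@H](O)C[C@H](C(C)C)C=C1
F3 | step 8 | (4S,5R)-4-[(3R)-1,1-dimethoxy-4-methylpentan-3-yl]-5-[(1R)-1-hydroxyethyl]cyclopent-2-en-1-one | O=C1C=C[C@@H]([C@@H](C(C)C)CC(OC)OC)[C@@H]1[C@@H](C)O
F4 | step 12 | (1S)-1-[(1R,4R,5R)-2-[(tert-butyldimethylsilyl)oxy]-5-[(3R)-1,1-dimethoxy-4-methylpentan-3-yl]-4-[(trimethylsilyl)ethynyl]cyclopent-2-en-1-yl]ethyl acetate | C[Si](C)(C)C#C[C@H]1C=C(O[Si](C)(C)C(C)(C)C)[C@@H]([C@H](C)OC(C)=O)[C@@H]1[C@@H](C(C)C)CC(OC)OC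
F5 | step 12 | (1S)-1-[(1R,2R,3S,4S)-2-[(3R)-1,1-dimethoxy-4-methylpentan-3-yl]-4-hydroxy-5-oxo-3-[(trimethylsilyl)ethynyl]cyclopentyl]ethyl acetate | C[Si](C)(C)C#C[C@H]1[C@H](O)C(=O)[C@@H]([C@H](C)OC(C)=O)[C@@H]1[C@@H](C(C)C)CC(OC)OC
F6 | step 12 | (1R,2S,3R,4R)-4-[(1S)-1-(acetyloxy)ethyl]-3-[(3R)-1,1-dimethoxy-4-methylpentan-3-yl]-5-oxo-2-[(trimethylsilyl)ethynyl]cyclopentyl (2R)-2-methylbutanoate | C[Si](C)(C)C#C[C@H]1[C@@H](OC(=O)[C@H](C)CC)C(=O)[C@@H]([C@H](C)OC(C)=O)[C@@H]1[C@@H](C(C)C)CC(OC)OC
F7 | step 12 | (1R,2S,3R,4R)-4-[(1S)-1-(acetyloxy)ethyl]-3-[(3R)-1,1-dimethoxy-4-methylpentan-3-yl]-2-ethynyl-5-oxocyclopentyl (2R)-2-methylbutanoate | C#C[C@H]1[C@@H](OC(=O)[C@H](C)CC)C(=O)[C@@H]([C@H](C)OC(C)=O)[C@@H]1[C@@H](C(C)C)CC(OC)OC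
F8 | step 13 | (1S)-1-[(1R,2S,3R,4S)-2-[(3R)-1,1-dimethoxy-4-methylpentan-3-yl]-3-(1-iodoethenyl)-5-oxo-4-{[(trifluoromethyl)sulfonyl]oxy}cyclopentyl]ethyl acetate | C=C(I)[C@H]1[C@H](OS(=O)(=O)C(F)(F)F)C(=O)[C@@H]([C@H](C)OC(C)=O)[C@@H]1[C@@H](C(C)C)CC(OC)OC
A1 | alternative 1 | (2E,7E)-trienal with spiro-dithiane and silyloxyethyl branch, Diels–Alder precursor | O=C/C=C/[C@H]([C@H](C)O[Si](C)(C)C(C)(C)C)C1(SCCCS1)C/C=C(\C)C=C
A2 | alternative 1 | trans-fused hydrindene carbaldehyde with spiro-dithiane at the future ketone carbon | CC=1[C@@H]2[C@H]([C@H]([C@H](C)O[Si](C)(C)C(C)(C)C)C3(SCCCS3)C2)[C@@H](C=O)CC1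
A3 | alternative 2 | 4-isopropylcyclohexanone carrying the 2-(triethylsilyloxy)-3-oxopropyl arm at C3, aldol precursor | O=C1C[C@H](C[C@@H](O[Si](CC)(CC)CC)C=O)[C@@H](C(C)C)CC1
A4 | alternative 2 | trans-fused hydroxy hydrindanone with ring A ketone | O=C1[C@@H]2[C@H](C[C@@H](O[Si](CC)(CC)CC)[C@@H]2O)[C@@H](C(C)C)CC1
A5 | alternative 3 | 2-diazo-1,3-diketone on the ketal-protected isopropylcyclohexane, insertion precursor | CC(=O)C(=[N+]=[N-])C(=O)[C@H](O[Si](C)(C)C(C)(C)C)[C@H]1C[C@@H](C(C)C)CCC12OCCO2
A6 | alternative 3 | trans-fused 2-acetylcyclopentanone with ring A ketal | C12(OCCO1)[C@@H]3[C@H]([C@H](C(C)=O)C(=O)[C@@H]3O[Si](C)(C)C(C)(C)C)[C@@H](C(C)C)CC2
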